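| setting | epsilon | delta | eta | flask |
|---|---|---|---|---|
| substrate | 0.058 M | 0.058 M | 0.058 M | 0.058 M |
| reagent | 0.80 equiv | 1.8 equiv | 1.2 equiv | 1.20 equiv |
| free catalyst | 2.2 mol% | 2.2 mol% | 3.3 mol% | 2.2 mol% |
| second catalyst | 2.5 mol% | 2.5 mol% | 2.5 mol% | 2.5 mol% |
| remark | run made earlier | run made earlier | run made earlier |  |

| run | time / h | product / % | substrate / % |
|---|---|---|---|
| epsilon | 0.250 | 0.6 | 96.4 |
| epsilon | 0.833 | 1.3 | 94.5 |
| epsilon | 1.33 | 1.2 | 92.8 |
| epsilon | 2.00 | 1.2 | 90.1 |
| epsilon | 3.00 | 3.8 | 86.8 |
| epsilon | 4.00 | 4.0 | 82.9 |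
| delta | 0.250 | 0 | 98.3 |
| delta | 0.833 | 0.5 | 95.4 |
| delta | 1.33 | 2.7 | 92.6 |
| delta | 2.00 | 2.9 | 88.8 |
| delta | 3.00 | 5.5 | 86.5 |
| delta | 4.00 | 8.5 | 83.6 |
| eta | 0.333 | 0.4 | 97.4 |
| eta | 0.667 | 0.6 | 93.5 |
| eta | 1.00 | 1.4 | 92.9 |
| eta | 2.00 | 4.9 | 87.4 |
| eta | 4.00 | 7.3 | 79.4 |

(readings scatter by 1 percentage point)

* apparent order in free catalyst when 30% of the substrate are converted (percent change of the rate of making product for one percent more free catalyst charged)
* apparent order in reagent when 30% of the substrate are converted (percent change of the rate of making product for one percent more reagent charged)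

- "the catalyst" is free catalyst with its forms; second catalyst is a second catalyst

Late in the eta run, intermediate (charge minus substrate minus product) reads 7.70% at 2.00 h and 13.3% at 4.00 h. Eta has the flask's reagent and second catalyst, so we take from it the lifetime of the intermediate, the area under its curve per unit of product made:

lifetime = 3.93 h

The second time is the one to 30% conversion. Epsilon and delta bracket the flask's reagent, and on average they have lost 16.7% by 4.00 h and lose 0.0310 h⁻¹ of the charge late on:

time to conversion = 8.27 h

We treat this as a floor, since epsilon's loss has slowed from 0.0660 h⁻¹ to 0.0360 h⁻¹. The ratio N of this time to the lifetime counts lifetimes elapsed. In our reckoning, product rate is the making rate of intermediate times (1 − exp(−N)), and we take the lifetime as inverse in reagent, so: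

N = 2.10, order in reagent = N/(exp(N) − 1) = 0.292

In this reckoning the reagent order falls as N grows, and the rate of making product comes to follow the making of intermediate rather than its use. The forecast gives 0.35 in free catalyst and 0.45 in reagent, holding that “30% conversion comes at about 7 h”; our reagent order is lower.

The flask gives 0.64 in free catalyst and 0.12 in reagent.

    substrate + free catalyst ⇌ free catalyst + intermediate (K = 1.50, k = 65.5 M⁻¹ h⁻¹)
    reagent + second catalyst + intermediate → second catalyst + product (k = 2520 M⁻² h⁻¹)
    2 free catalyst ⇌ resting dimer (K = 4830 M⁻¹, k = 235 M⁻¹ h⁻¹)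

The flask reaches that conversion at 12.7 h, later than our floor. That is 3.24 lifetimes, for which the rule gives 0.132. For the delta run, our lifetime taken inverse in reagent is 2.62 h, and intermediate (charge minus substrate minus product) reads 8.30% at 2.00 h and 7.90% at 4.00 h.

(Readings and results were computed with constants of no real substance; the scatter is artificial.)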